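## Structural features

The target (C23H33NO3) has five rings. A cyclopentene (ring A) and a cyclopentane bearing CO2Me (ring B) form a bicyclo[3.3.0]octene whose tetrasubstituted alkene is shared with a cycloheptene (ring C); ring C and an N-methylpiperidine (ring D) make up an 8-azabicyclo[4.3.1]decene, and the one-carbon bridge of that bicycle is also the spiro carbon of a 6-ethyl-3,4-dihydro-2H-pyran (ring E). Working numbering used throughout: C1 (quaternary bridgehead), C2=C3 (alkene; C2 belongs to rings A, B and C), C4, C5, C6 (bridgehead CH), C7, N8, C9, C10 (spiro bridge); C11 (CH at the A/B fusion), C12 and C13 complete ring A; C14 (CH–CO2Me) and C15 complete ring B; C16 (OCH2), C17, C18 (=CH) and C19 (C–Et) complete ring E. The five stereocentres form two contiguous sets joined at C1: C6–C10–C1, in which C10 and C1 are vicinal quaternary carbons, and C11–C14 on ring B. The C1/C6 relationship is dictated by the one-carbon bridge; at C10 the oxygen-bearing C16 lies over ring C and C17 over ring D; on ring B the hydrogens at C11 and C14 are cis and point to the face of C9, so the ester sits cis to C12 and C10, on the concave and less stable side of the diquinane. Fragile groups are the cyclic enol ether (acid, electrophiles, hydrogenation), the epimerisable C14, the basic tertiary amine and the tetrasubstituted C2=C3 alkene, which could migrate. The real difficulty is the congested C1/C10 pair with a defined spiro configuration on a bridging carbon, together with a contra-thermodynamic ester next to an allylic ring-fusion hydrogen. The key step exploits the fact that ring A is a cyclopentene fused to the cycloheptene through C2=C3 with C11 attached to C2: this is the alkene position of the thermodynamic Nazarov product of a 2-acryloylcycloheptene, and the ketone left by the cyclisation stands on C11, the carbon to which ring B must be joined.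

## Logic of the disconnections

20 ⇒ 17. Cut: the O–C19 bond of the enol ether (and the O–Si bond that masks the hydroxyl). A cyclic enol ether is the dehydrated hemiketal of a δ-hydroxy ketone, so ring E and the most acid-labile group disappear together. The forward step must be an acid-catalysed cyclodehydration that gives the endocyclic alkene and leaves C14 and C2=C3 alone.

17 ⇒ 16. Cut: the C11–H and C14–H bonds (and the two C–H bonds of C17/C18). The two ring B hydrogens are cis and on the face away from C16, so one syn addition of hydrogen can set both centres and place the ester in its less stable position without any enolate chemistry. The gain is a flat ring B with no stereocentres. The demand is regioselectivity for the ester-bearing double bond of a dienoate and attack from the C9 face.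

16 ⇒ 14 + 15. Cut: C17=C18. The four carbons C18, C19 and ethyl arrive with the ketone already in place, and the aldehyde partner has no α-hydrogen. The demand is olefination of a neopentyl aldehyde under conditions too mild to disturb the dienoate.

14 ⇒ 13 ⇒ 12. Cut: O–Si, then C10–C16. The spiro carbon is made quaternary by adding the smallest possible electrophile last, to an enol at C10 that already carries C17, so that C16 takes the more open face. The gain is the loss of a quaternary stereocentre. The demand is facial selectivity at the bridging carbon and no retro-aldol afterwards.

12 ⇒ 10. Cut: C10–C17. The bridging ketone left by the construction of the azabicycle is the natural handle for a one-carbon homologation. The demand is olefination of a hindered ketone in the presence of a dienoate.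

10 ⇒ 9. Cut: C11=C14. Ring B is opened to a propanoate arm and a ring A ketone; no activating group is needed on the arm. The demand is that the least acidic carbonyl partner react, which calls for reversible, thermodynamic conditions with an irreversible dehydration at the end.

9 ⇒ 8 (key). Cut: C3–C13. A cyclopentenone fused through its tetrasubstituted alkene is the retron of a Nazarov cyclisation; the precursor is a simple bicycle with an acryloyl group. The demand is an acid strong enough for an unsubstituted vinyl ketone next to an ammonium centre, with alkene position under thermodynamic control.

8 ⇒ 6 + 7. Cut: C2–C11 and C11–C12, the two bonds to the carbonyl carbon, which comes from a one-carbon gas. A three-component coupling assembles the dienone from an enol sulfonate. The demand is carbonyl insertion before transmetalation and careful handling of a reactive Michael acceptor.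

6 ⇒ 5 ⇒ 4. Cut: O–S; then no bond at all, only the separation of antipodes. The ketone of 5 has a single enolisable position, and the bridgeheads of 4 cannot racemise. The demand is a preparative separation in which half the material is lost early.

4 ⇒ 3. Cut: C1–C9, C9–N8, N8–C7 and C7–C6. A double Mannich annulation removes ring D and both bridgehead stereocentres at once and leaves a monocycle. The demand is reaction at C1 and C6 only, under conditions that do not cleave the non-enolisable 1,3-diketone.

3 ⇒ 1 + 2. Cut: C1–C15. A Michael addition joins the two commercial compounds; the only demand is to stop at mono-addition.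

## Other disconnections considered

Alternative 1: The cut is the C1–C10 bond between the two quaternary carbons. In the forward direction the seven-membered lactone A2, whose ester oxygen sits on the tertiary allylic C3 next to a C1=C2 alkene, is enolised at C10 and silylated; the silyl ketene acetal undergoes an Ireland–Claisen ring contraction to the acid A1, forming C1–C10, breaking C3–O and moving the alkene to C2=C3. In its favour: the hardest bond is formed intramolecularly and stereospecifically. The C3 stereocentre is relayed to C1, and the ring fixes the ketene acetal geometry, so both quaternary centres come from one suprafacial event with no regiochemical question about the alkene. On predictability of the spiro configuration this alternative is better than the chosen plan, which depends on facial selectivity in an intermolecular aldol. Against it here: two fully substituted termini would have to bond through a boat-like transition state within a contracting ring, while the tertiary allylic carboxylate can ionise or eliminate. A2 already contains rings A and B with C11 and C14 set and needs esterification of a hindered tertiary alcohol. After A1, ring D must still be closed at the neopentyl C9 and ring E built from an allyl group and a hindered acid. Structure: the alternative attacks the quaternary pair directly, whereas the chosen plan takes C1 from a Michael addition and C10 from a ketone. Mechanism: a pericyclic step with built-in stereocontrol against a cationic electrocyclisation that carries no stereochemical information; the Nazarov step is the simpler event, the Claisen the more informative. Step economy: the chosen plan should be clearly shorter, because rings C and D arise in two steps from a monocycle.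

Alternative 2: The cut is ring E at C10–C17 and O–C16. In the forward direction the ketene dithioacetal A4 on the bridging carbon reacts as the electron-rich 2π partner with ethyl vinyl ketone A5 as heterodiene (inverse-electron-demand hetero-Diels–Alder), giving the spiro-dihydropyran A3 in which C16 is still a 1,3-dithiane. In its favour: it starts from the same kind of bridging ketone as the chosen plan (for example 10), so it fits the Nazarov strategy as an end-game. Ring E, the ethyl group and the enol ether would arrive in one step, and the polarisation of both partners leaves no doubt about regiochemistry. On step economy for ring E it is the better proposal, about two or three steps against six. Against it here: a tetrasubstituted ketene dithioacetal on a bridging carbon is a hindered partner and may need a Lewis acid that the enol ether product would not tolerate. The sterically controlled bond is C10–C17, and by the facial analysis used for step 9 the enone carbon should enter from the cycloheptene face, putting C17 over ring C, the opposite spiro configuration. The final desulfurisation (Ni2B or Bu3SnH) must spare an enol ether and the tetrasubstituted alkene. Structure: equal, since both plans make the spiro centre from the C10 ketone. Mechanism: an asynchronous [4+2] that forms the C–C bond on the open face, against an aldol in which the small C16 electrophile comes last; for spiro stereocontrol the chosen plan should be better. Step economy: the alternative is better if the cycloaddition proceeds.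

Alternative 3: The cut removes rings A and B together. In the forward direction, triplet-sensitised irradiation of the bridgehead-substituted bicyclo[2.2.2]octenone A7 effects an oxa-di-π-methane rearrangement (1,2-acyl shift and cyclopropane closure) to the tricyclic cyclopropyl ketone A6, from which reductive opening of the cyclopropane would give the cis-diquinane. In its favour: the rearrangement is stereospecific, A7 should be readily made by a Diels–Alder route and can be obtained enantiopure, and the C11 ring-fusion hydrogen is fixed by the skeleton. On certainty at C11 it is better than the chosen plan, which sets that centre by a late hydrogenation. Against it here: A6 contains only the carbocyclic diquinane and a chain. The azabicycle, both quaternary centres, the tetrasubstituted alkene, the seven-membered ring and the spiro ring would all have to be built around it, with several C–C bonds formed at neopentyl or quaternary positions and no rigid bicycle to direct them. Structure: complementary; it starts from the opposite end of the molecule. Mechanism: the photochemical step is as reliable as, or more predictable than, an acid Nazarov cyclisation of an unsubstituted vinyl ketone. Step economy: clearly worse overall.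

Key step: step 6

Remark on the chemistry: which antipode of 4 is 5 cannot be predicted from the separation in step 3; it is assumed that the assignment is made by X-ray analysis of a crystalline salt of the collected enantiomer before the route proceeds.

## Route

Step 1
Reactants: 1 cycloheptane-1,3-dione; 2 methyl acrylate
Product: 3 methyl 3-(2,7-dioxocycloheptyl)propanoate
Conditions: 2 (1.05 equiv), Et3N (0.3 equiv), MeCN, 50 °C
Reagents that add atoms: none
Why: Michael addition of the doubly activated C–H of the 1,3-dione to the acrylate; the mono-adduct is more hindered than 1, so control of stoichiometry should hold back the bis-adduct, and no stereocentre is formed.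

Step 2
Reactants: 3 methyl 3-(2,7-dioxocycloheptyl)propanoate
Product: 4 rac-methyl 3-(8-methyl-2,10-dioxo-8-azabicyclo[4.3.1]decan-1-yl)propanoate
Conditions: MeNH2·HCl (1.1 equiv), (CH2O)n (2.2 equiv), AcOH, 80 °C; NaHCO3 aq.
Reagents that add atoms: methylamine hydrochloride, CN.Cl; paraformaldehyde (as formaldehyde), C=O
Why: Double Mannich annulation: the first iminium ion is taken up by the enol of the 1,3-dione carbon (C1), the tethered second iminium ion by the α′-enol (C6), closing the piperidone; a one-carbon bridge can only span C1 and C6 cis, so one relative configuration results as the racemate. The acidic medium keeps free amine low and so protects the non-enolisable 1,3-diketone from retro-Claisen cleavage.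

Step 3
Reactants: 4 rac-methyl 3-(8-methyl-2,10-dioxo-8-azabicyclo[4.3.1]decan-1-yl)propanoate
Product: 5 methyl 3-[(1R,6R)-8-methyl-2,10-dioxo-8-azabicyclo[4.3.1]decan-1-yl]propanoate
Conditions: preparative SFC, amylose tris(3,5-dimethylphenylcarbamate) stationary phase, CO2/i-PrOH (no amine additive)
Reagents that add atoms: none
Why: Resolution of a racemate by chromatography on a chiral stationary phase; both bridgeheads are configurationally locked (C1 quaternary, C6 unable to enolise towards a bridgehead), so the separated antipode cannot racemise in later steps.

Step 4
Reactants: 5 methyl 3-[(1R,6R)-8-methyl-2,10-dioxo-8-azabicyclo[4.3.1]decan-1-yl]propanoate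
Product: 6 methyl 3-[(1R,6R)-8-methyl-10-oxo-2-(trifluoromethylsulfonyloxy)-8-azabicyclo[4.3.1]dec-2-en-1-yl]propanoate
Conditions: KN(SiMe3)2 (1.05 equiv), THF, −78 °C; PhNTf2 (1.1 equiv), −78 → 0 °C
Reagents that add atoms: N-phenylbis(trifluoromethanesulfonimide), FC(F)(F)S(=O)(=O)N(c1ccccc1)S(=O)(=O)C(F)(F)F
Why: Enol triflate formation by O-sulfonylation of the kinetic potassium enolate: C3–H2 is the only position at which either ketone can enolise (C1 is quaternary, C6 is a bridgehead of the C10 ketone) and is more acidic than the ester CH2; the non-nucleophilic base spares the cleavage-prone diketone.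

Step 5
Reactants: 6 enol triflate; 7 tributyl(vinyl)stannane
Product: 8 methyl 3-[(1S,6R)-8-methyl-10-oxo-2-(prop-2-enoyl)-8-azabicyclo[4.3.1]dec-2-en-1-yl]propanoate
Conditions: 7 (1.2 equiv), CO (1 atm), Pd(PPh3)4 (5 mol %), LiCl (3 equiv), THF, 55 °C; BHT on isolation
Reagents that add atoms: carbon monoxide, [C-]#[O+]
Why: Carbonylative Stille coupling: oxidative addition of the alkenyl triflate to zerovalent palladium, CO insertion to the acyl complex, transmetalation from the vinylstannane and reductive elimination give the cross-conjugated dienone, with LiCl supplying the chloride needed for turnover. The acryloyl group is a reactive Michael acceptor, so 8 is kept cold and used at once.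

Step 6
Reactants: 8 acryloyl azabicycle (cross-conjugated dienone)
Product: 9 tricyclic ring A enone (cyclopent-2-enone fused at C2=C3, ketone on C11)
Conditions: MeSO3H (10 equiv), CH2Cl2, 0 → 25 °C (CF3SO3H if sluggish); NaHCO3 aq.
Reagents that add atoms: none
Why: After N-protonation, O-protonation of the dienone gives a hydroxypentadienyl cation that undergoes thermally allowed conrotatory 4π-electrocyclisation, bonding C3 to the unsubstituted vinyl terminus C13 and closing the five-membered ring A. The resulting oxyallyl cation loses the proton on C3, so the ring-fusion centre created transiently by the conrotation is erased and no stereocentre is at stake. The closest known reaction type is the Brønsted-acid Nazarov cyclisation of 1-acryloylcycloalkenes to ring-fused cyclopentenones. The only selectivity needed is the position of the alkene: under equilibrating acid the product settles as the tetrasubstituted C2=C3 enone, the thermodynamic isomer, still conjugated with the C11 ketone. The substrate secures the rest: the C10 ketone cannot enolise (quaternary C1, bridgehead C6), the ammonium centre is inert and the methyl ester tolerates anhydrous acid. The new ketone stands on C11, the carbon that ring B must bond to.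

Step 7
Reactants: 9 tricyclic ring A enone
Product: 10 tetracyclic dienoate (ring B closed; C2=C3–C11=C14–CO2Me)
Conditions: NaOMe (2 equiv), MeOH, 3 Å MS, 65 °C; AcOH quench
Reagents that add atoms: none
Why: Intramolecular aldol condensation: 5-exo-trig addition of the ester enolate carbon C14 to the C11 ketone, then E1cB loss of water. Under reversible methoxide conditions all enolates interconvert, but ring B is the only ring of sensible size that can form, and dehydration to the fully conjugated dienoate makes the closure irreversible. Methanol makes transesterification degenerate, the sieves keep the released water from saponifying the ester, and no stereocentre is formed.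

Step 8
Reactants: 10 tetracyclic dienoate
Product: 12 C10-formyl tetracyclic dienoate, via methyl enol ether 11 (not isolated)
Conditions: Ph3P(CH2OMe)Cl (3 equiv), KN(SiMe3)2 (2.9 equiv), THF, 0 → 45 °C; then 2 M HCl aq., THF, 25 °C; NaHCO3 aq.
Reagents that add atoms: (methoxymethyl)triphenylphosphonium chloride, COC[P+](c1ccccc1)(c1ccccc1)c1ccccc1.[Cl-]; water, O
Why: Wittig methoxymethylenation of the only ketone left (the strained, non-enolisable C10 carbonyl), then acid hydrolysis of the enol ether to the homologated aldehyde. The configuration of the new C10–H is of no consequence because C10 is enolised again in step 9.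

Step 9
Reactants: 12 C10-formyl tetracyclic dienoate
Product: 13 C10 quaternary hydroxymethyl aldehyde (CH2OH over ring C, CHO over ring D)
Conditions: 37% aq. CH2O (5 equiv), Et3N (0.5 equiv), THF/MeOH, 40 °C
Reagents that add atoms: formaldehyde, C=O
Why: Crossed aldol reaction of an α-branched aldehyde with formaldehyde under tertiary-amine catalysis: the exocyclic enol at C10 should be attacked from the cycloheptene face, which offers the planar sp2 C2 and one syn-axial hydrogen, rather than from the piperidine face with two syn-axial hydrogens, so C16 comes to lie over ring C and the formyl carbon C17 over ring D. The addition is reversible and the same isomer, with the larger CH2OH in the more open site, should also be favoured at equilibrium; the product has no α-hydrogen, so it can neither dehydrate nor add a second time.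

Step 10
Reactants: 13 C10 quaternary hydroxymethyl aldehyde
Product: 14 tert-butyldimethylsilyl ether of 13
Conditions: TBSCl (1.5 equiv), imidazole (3 equiv), DMF, 25 °C
Reagents that add atoms: tert-butyldimethylsilyl chloride, CC(C)(C)[Si](C)(C)Cl
Why: Silylation of the neopentyl primary alcohol; the silyl ether blocks retro-aldol loss of formaldehyde in step 11 and removes a hydroxyl that would steer the iridium catalyst of step 12 to the wrong face of ring B.

Step 11
Reactants: 14 silyl ether aldehyde; 15 diethyl (2-oxobutyl)phosphonate
Product: 16 (E)-enone with the C17=C18–C19(=O)Et side chain on C10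
Conditions: 15 (1.5 equiv), NaH (1.4 equiv), THF, 0 → 40 °C
Reagents that add atoms: none
Why: Horner–Wadsworth–Emmons olefination of the non-enolisable neopentyl aldehyde with the sodium salt of the β-ketophosphonate gives the (E)-enone and brings in C18, C19 and the ethyl group; the stabilised phosphonate anion is too weak a base to deprotonate the dienoate.

Step 12
Reactants: 16 (E)-enone dienoate
Product: 17 saturated keto ester (C11–H and C14–H cis on the C9 face; CO2Me cis to C12; C2=C3 retained)
Conditions: HBF4·OEt2 (1.0 equiv), CH2Cl2; [Ir(cod)(PCy3)(py)]PF6 (10 mol %), H2 (10 bar), 25 °C; NaHCO3 aq.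
Reagents that add atoms: none
Why: Homogeneous hydrogenation with a cationic iridium phosphine/pyridine complex, the catalyst class that reduces tetrasubstituted alkenes and is guided by a neighbouring carbonyl oxygen: the ester-bearing C11=C14 bond should be reduced by syn addition in preference to the more buried, unfunctionalised C2=C3 bond, and the side-chain enone C=C is saturated on the way. Both hydrogens should enter from the face of ring B opposite to the C16H2OSi group that overhangs it, which sets C11–H and C14–H cis and leaves the ester on the concave face as required; the amine is masked as its tetrafluoroborate so that it does not bind iridium.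

Step 13
Reactants: 17 saturated keto ester
Product: 20 target amino ester CNP0159589.3, via hydroxy ketone 18 (not isolated), via cyclic methyl ketal 19 (not isolated)
Conditions: TsOH·H2O (1.3 equiv), MeOH, 25 °C; then PhMe, 5 Å MS, 90 °C; NaHCO3 aq.
Reagents that add atoms: none
Why: Acid methanolysis of the silyl ether, ketalisation of the δ-hydroxy ketone to the six-membered methyl ketal and acid-catalysed loss of methanol on heating (cyclodehydration to the endocyclic enol ether). No base is used after step 12, so the epimerisable C14 is not put at risk, and the enol ether is made last because it would not survive steps 6, 8 or 12.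

## Compound list

1 | cycloheptane-1,3-dione | O=C1CCCCC(=O)C1 | starting material
2 | methyl acrylate | C=CC(=O)OC | starting material
3 | methyl 3-(2,7-dioxocycloheptyl)propanoate | COC(=O)CCC1C(=O)CCCCC1=O | intermediate
4 | rac-methyl 3-(8-methyl-2,10-dioxo-8-azabicyclo[4.3.1]decan-1-yl)propanoate (racemate; the bridge forces C1 and C6 cis) | O=C1C2CCCC(=O)C1(CCC(=O)OC)CN(C)C2 | intermediate
5 | methyl 3-[(1R,6R)-8-methyl-2,10-dioxo-8-azabicyclo[4.3.1]decan-1-yl]propanoate | O=C1[C@@H]2CCCC(=O)[C@@]1(CCC(=O)OC)CN(C)C2 | intermediate
6 | methyl 3-[(1R,6R)-8-methyl-10-oxo-2-(trifluoromethylsulfonyloxy)-8-azabicyclo[4.3.1]dec-2-en-1-yl]propanoate | O=C1[C@@H]2CCC=C(OS(=O)(=O)C(F)(F)F)[C@@]1(CCC(=O)OC)CN(C)C2 | intermediate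
7 | tributyl(vinyl)stannane | C=C[Sn](CCCC)(CCCC)CCCC | starting material
8 | methyl 3-[(1S,6R)-8-methyl-10-oxo-2-(prop-2-enoyl)-8-azabicyclo[4.3.1]dec-2-en-1-yl]propanoate (Nazarov precursor) | O=C1[C@@H]2CCC=C(C(=O)C=C)[C@@]1(CCC(=O)OC)CN(C)C2 | intermediate
9 | tricyclic ring A enone: cyclopent-2-enone fused at C2=C3 of the azabicycle (ketone on C11), C10 ketone, CH2CH2CO2Me on C1, N-methyl; C1 and C6 as in 5 | O=C1[C@@H]2CCC3=C(C(=O)CC3)[C@@]1(CCC(=O)OC)CN(C)C2 | intermediate
10 | tetracyclic dienoate: ring B closed, C2=C3 and C11=C14 conjugated, CO2Me on C14, C10 ketone | O=C1[C@@H]2CCC3=C4C(CC3)=C(C(=O)OC)C[C@@]41CN(C)C2 | intermediate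
11 | C10 methoxymethylidene derivative of 10 (E/Z mixture) | COC=C1[C@@H]2CCC3=C4C(CC3)=C(C(=O)OC)C[C@@]41CN(C)C2 | intermediate (not isolated)
12 | C10-formyl tetracyclic dienoate (C10–H; both C10 epimers) | O=CC1[C@@H]2CCC3=C4C(CC3)=C(C(=O)OC)C[C@@]41CN(C)C2 | intermediate
13 | C10 quaternary hydroxymethyl aldehyde: CH2OH (C16) over ring C, CHO (C17) over ring D | O=C[C@@]1(CO)[C@@H]2CCC3=C4C(CC3)=C(C(=O)OC)C[C@@]41CN(C)C2 | intermediate
14 | tert-butyldimethylsilyl ether of 13 | O=C[C@@]1(CO[Si](C)(C)C(C)(C)C)[C@@H]2CCC3=C4C(CC3)=C(C(=O)OC)C[C@@]41CN(C)C2 | intermediate
15 | diethyl (2-oxobutyl)phosphonate | CCC(=O)CP(=O)(OCC)OCC | starting material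
16 | (E)-enone: C10 bears CH2OTBS and (E)-CH=CH–C(=O)Et; dienoate as in 10 | CCC(=O)/C=C/[C@@]1(CO[Si](C)(C)C(C)(C)C)[C@@H]2CCC3=C4C(CC3)=C(C(=O)OC)C[C@@]41CN(C)C2 | intermediate
17 | saturated keto ester: C10 bears CH2OTBS and 3-oxopentyl; H–C11 and H–C14 cis on the C9 face, CO2Me cis to C12; C2=C3 retained | CCC(=O)CC[C@@]1(CO[Si](C)(C)C(C)(C)C)[C@@H]2CCC3=C4[C@H](CC3)[C@H](C(=O)OC)C[C@@]41CN(C)C2 | intermediate
18 | δ-hydroxy ketone (desilylated 17) | CCC(=O)CC[C@@]1(CO)[C@@H]2CCC3=C4[C@H](CC3)[C@H](C(=O)OC)C[C@@]41CN(C)C2 | intermediate (not isolated)
19 | ring E methyl ketal (spiro 2-ethyl-2-methoxytetrahydropyran; both C19 epimers) | CCC1(OC)CC[C@@]2(CO1)[C@@H]1CCC3=C4[C@H](CC3)[C@H](C(=O)OC)C[C@@]42CN(C)C1 | intermediate (not isolated)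
20 | CNP0159589.3 | CCC1=CC[C@@]2(CO1)[C@@H]1CCC3=C4[C@H](CC3)[C@H](C(=O)OC)C[C@@]42CN(C)C1 | target

## Step count and least certain steps

Total step count: 13. Longest linear sequence: 13 steps (1 to 20).

Step 6 (key step). What may go wrong: polymerisation or conjugate addition at the unsubstituted acryloyl group while the electrocyclisation is slow, because the pentadienyl cation has no stabilising substituent and must form next to an ammonium centre. A 1,2-shift from the quaternary C1 to the cationic C2 of the oxyallyl cation could also compete with proton loss. Fallback, from 6 back to 9: carbonylative Stille coupling of 6 with (E)-tributyl[2-(trimethylsilyl)vinyl]stannane gives the β-silyl dienone F1. A silicon-directed Nazarov cyclisation (FeCl3, 2.2 equiv, CH2Cl2, −30 °C) is steered and terminated by the β-silicon effect and gives, after loss of the silyl group, the cis-fused C12=C13 enone F2 at low temperature. DBU in toluene at 80 °C then moves the alkene into the conjugated tetrasubstituted position of 9.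

Step 7. What may go wrong: slow closure, because the ester is the least acidic carbonyl partner and only a small equilibrium share of its enolate is present, and saponification of the ester by the water released in the dehydration. Fallback, from 6 back to 10: the ester CH2 of 6, the only acidic site of that compound, is brominated through its lithium enolate (LiN(i-Pr)2, THF, −78 °C; BrCCl2CCl2Br) to give the α-bromo ester triflate F3. Carbonylative Stille coupling as in step 5 and Nazarov cyclisation as in step 6 give the bromo dienone F4 and the bromo enone F5. SmI2 (2.2 equiv, THF, −78 °C) then forms the samarium ester enolate in the presence of the ketone (intramolecular Reformatsky reaction) to give the β-hydroxy ester F6, and SOCl2/pyridine dehydrates the tertiary alcohol to 10.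

Step 8. What may go wrong: incomplete olefination of the hindered bridging ketone, and γ-deprotonation of the dienoate by the basic ylide leading to double-bond isomers. Fallback, from 10 back to 12: Corey–Chaykovsky reaction with the smaller dimethylsulfonium methylide (Me3SI, KN(SiMe3)2, THF/DMSO, 0 °C) gives the spiro-epoxide F7. Meinwald rearrangement with MgBr2·OEt2 (1,2-hydride shift) then gives 12.

Step 9. What may go wrong: poor or inverted facial selectivity in the attack of formaldehyde on the C10 enol, because the two faces differ only by one syn-axial hydrogen and the shape of the flattened ring C; retro-aldol loss of formaldehyde on handling. Fallback, from 12 back to 17, for the case that electrophiles prefer the piperidine face: the order in which the two carbon substituents are introduced is exchanged. Michael addition of 12 to pent-1-en-3-one (DBU cat., MeCN) gives the keto aldehyde F8, with the C17 chain over ring D and the formyl group, now C16, over ring C. NaBH(OAc)3 reduces the aldehyde selectively to the hydroxy ketone F9, TBSCl/imidazole gives the silyl ether F10, and hydrogenation under the conditions of step 12 gives 17.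

Step 12. What may go wrong: addition of hydrogen across the ends of the diene or further reduction of C2=C3, insufficient preference for the C9 face, and deactivation of the iridium catalyst by the substrate. Fallback, from 16 back to 17: the two reductions are separated and the ester is exchanged for a carboxylic acid as the directing group. [(Ph3P)CuH]6 reduces the side-chain enone conjugatively to the ketone F10 already described in the fallback to step 9. LiOH in THF/H2O gives the dienoic acid F11. Ru(OAc)2(BINAP), as the enantiomer chosen to reinforce the substrate bias, with H2 in MeOH hydrogenates the α,β-bond through the bound carboxylate to give the saturated acid F12 with cis hydrogens. Me3SiCHN2 in MeOH/PhMe re-forms the methyl ester 17 without base.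

## Further compounds

F1 | step 6 | β-silyl dienone: 8 with an (E)-2-(trimethylsilyl)vinyl ketone in place of the vinyl ketone | O=C1[C@@H]2CCC=C(C(=O)/C=C/[Si](C)(C)C)[C@@]1(CCC(=O)OC)CN(C)C2
F2 | step 6 | cis-fused ring A enone with the C12=C13 double bond (H on C2 and C3; mixture at the new ring fusion) | O=C1[C@@H]2CCC3C=CC(=O)C3[C@@]1(CCC(=O)OC)CN(C)C2
F3 | step 7 | α-bromo ester triflate: 6 with Br on C14 (both C14 epimers) | O=C1[C@@H]2CCC=C(OS(=O)(=O)C(F)(F)F)[C@@]1(CC(Br)C(=O)OC)CN(C)C2
F4 | step 7 | bromo dienone: 8 with Br on C14 (both C14 epimers) | O=C1[C@@H]2CCC=C(C(=O)C=C)[C@@]1(CC(Br)C(=O)OC)CN(C)C2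
F5 | step 7 | bromo enone: 9 with Br on C14 (both C14 epimers) | O=C1[C@@H]2CCC3=C(C(=O)CC3)[C@@]1(CC(Br)C(=O)OC)CN(C)C2
F6 | step 7 | β-hydroxy ester: ring B closed, tertiary OH on C11, H on C14 (mixture at C11 and C14) | O=C1[C@@H]2CCC3=C4C(O)(CC3)C(C(=O)OC)C[C@@]41CN(C)C2
F7 | step 8 | C10 spiro-epoxide of 10 (either epimer at C10) | O1CC12[C@@H]3CCC4=C5C(CC4)=C(C(=O)OC)C[C@@]52CN(C)C3
F8 | step 9 | keto aldehyde: C10 bears CHO (over ring C) and 3-oxopentyl (over ring D); dienoate as in 10 | CCC(=O)CC[C@@]1(C=O)[C@@H]2CCC3=C4C(CC3)=C(C(=O)OC)C[C@@]41CN(C)C2
F9 | step 9 | hydroxy ketone: C10 bears CH2OH and 3-oxopentyl; dienoate as in 10 | CCC(=O)CC[C@@]1(CO)[C@@H]2CCC3=C4C(CC3)=C(C(=O)OC)C[C@@]41CN(C)C2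
F10 | step 9 | tert-butyldimethylsilyl ether of F9 | CCC(=O)CC[C@@]1(CO[Si](C)(C)C(C)(C)C)[C@@H]2CCC3=C4C(CC3)=C(C(=O)OC)C[C@@]41CN(C)C2
F11 | step 12 | dienoic acid: F10 with CO2H in place of CO2Me | CCC(=O)CC[C@@]1(CO[Si](C)(C)C(C)(C)C)[C@@H]2CCC3=C4C(CC3)=C(C(=O)O)C[C@@]41CN(C)C2
F12 | step 12 | saturated acid: 17 with CO2H in place of CO2Me | CCC(=O)CC[C@@]1(CO[Si](C)(C)C(C)(C)C)[C@@H]2CCC3=C4[C@H](CC3)[C@H](C(=O)O)C[C@@]41CN(C)C2
A1 | alternative 1 | tricyclic C10 carboxylic acid with C10-allyl, C1–CH2OTBS and C6–CH2N(Me)Boc, rings A, B and C closed | C=CC[C@@]2(C(=O)O)[C@@H](CN(C)C(=O)OC(C)(C)C)CCC3=C4[C@H](CC3)[C@H](C(=O)OC)C[C@@]42CO[Si](C)(C)C(C)(C)C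
A2 | alternative 1 | seven-membered lactone: ester oxygen on tertiary C3, C1=C2 alkene in ring B, allyl on the α-carbon C10 (α-carbon epimers) | C=CCC1C(=O)O[C@]2(CC[C@@H]1CN(C)C(=O)OC(C)(C)C)CC[C@H]3C2=C(CO[Si](C)(C)C(C)(C)C)C[C@H]3C(=O)OC
A3 | alternative 2 | spiro-dihydropyran with C16 masked as a 1,3-dithiane | CCC1=CC[C@@]2(C5(O1)SCCCS5)[C@@H]1CCC3=C4[C@H](CC3)[C@H](C(=O)OC)C[C@@]42CN(C)C1
A4 | alternative 2 | C10 ketene dithioacetal (1,3-dithian-2-ylidene on the bridging carbon), ring B complete | S1CCCSC1=C1[C@@H]2CCC3=C4[C@H](CC3)[C@H](C(=O)OC)C[C@@]41CN(C)C2
A5 | alternative 2 | ethyl vinyl ketone (pent-1-en-3-one) | CCC(=O)C=C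
A6 | alternative 3 | methyl 4-(3-oxotricyclo[3.3.0.0(2,8)]octan-8-yl)butanoate | O=C1C[C@H]2CC[C@@]3(CCCC(=O)OC)[C@@H]1[C@@H]23
A7 | alternative 3 | methyl 4-(2-oxobicyclo[2.2.2]oct-5-en-1-yl)butanoate | O=C1C[C@H]2CC[C@]1(CCCC(=O)OC)C=C2
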